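Remark on the chemistry: chain atoms are numbered as in 15 throughout (aryl rings on C1 and C7, acetate on C3, hydroxyl on C5), also where the systematic name of an intermediate uses other locants; because diol 12 is C2-symmetric, both directions of numbering describe the same compound.

## Structural features

Compound 15 is an acyclic 1,7-diarylheptane in which two 4-hydroxy-3-methoxyphenyl rings are joined to C1 and C7 of an unbranched seven-carbon chain, and the two arenes are the only rings. The chain carries oxygen on C3 (as acetate) and on C5 (as free hydroxyl), and these two stereocentres are not adjacent but stand in a 1,3-relationship across the C4 methylene, both S, which is the anti arrangement. The parent 3,5-diol is C2-symmetric, so its hydroxyls are homotopic, acetylation of either gives the same monoester and a 1,3-acetyl shift is degenerate, which leaves only the question of mono- against bis-acylation. The fragile groups are the secondary acetate, which would not survive hydride, strong base or organometallic reagents, and the two free phenols, which are easily oxidised and would bind Ti(OiPr)4. The phenols are therefore carried as benzyl ethers and the acetate is introduced late. The real difficulty is absolute and relative control of two carbinol centres on a flexible chain that offers no other stereochemical handle. The key step uses the C3–C4–C5 segment, in which a C5 carbinol next to an (E)-C3=C4 alkene can be epoxidised so that oxygen arrives on C3 and C4 in a fixed relation to C5, and later loss of the C4–O bond to hydride leaves exactly the anti C3–O/C5–O pattern.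

## Logic of the disconnections

15 to 14: the two phenolic O–H bonds are replaced by O–CH2Ph bonds. The phenols must be masked through the organometallic, titanium and hydride steps, and a benzyl ether is the mask that can be removed last without base or fluoride. The forward step has to cleave two aryl benzyl ethers while leaving the acetate, the C5 hydroxyl and the C1/C7 benzylic C–C bonds alone.

14 to 12 (through 13): the acyl C–O bond at the C3 oxygen is cut. This returns a C2-symmetric diol, so two different oxygen functions become one repeated unit. The forward step must deliver exactly one acetyl group. Tying both oxygens to a single orthoester carbon in 13 and hydrolysing it does this, and because the oxygens are homotopic no regiochemistry is involved.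

12 to 11: the C4–H bond that the forward step makes is cut and C4 is tied back to the C3 oxygen as an oxirane. The 1,3-dioxygen pattern thereby becomes a contiguous C3/C4/C5 array that an alkene next to a carbinol can provide. The forward step must put hydride on C4 and not on C3, which calls for delivery from the C5 oxygen.

11 to 10 (key disconnection): the C3–O and C4–O bonds of the oxirane are cut. Three stereocentres are traded for a racemic (E)-allylic alcohol with none that needs control. The forward step must choose one enantiomer of 10 and one alkene face at the same time, which is the task of a chiral tartrate-bound titanium peroxide.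

10 to 8 and 9: the C3=C4 double bond is cut. This gives two fragments of similar size, 9 carrying C1–C3 and 8 carrying C4–C7, each with one extra terminal methylene that is lost in the forward step. The forward metathesis must favour cross- over homo-coupling and give the E alkene.

8 to 6 and 7, and 9 to 6: in 8 the C4–C5 bond is cut, and in 9 the terminal C=C bond at C3 is cut. Both fragments then come from the single aldehyde 6, whose carbonyl carbon becomes C5 in one and C3 in the other. The forward steps are a carbonyl addition that may be unselective, since the resolution comes later, and a methylenation.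

6 to 5 to 3 (through 4): the oxidation level of the terminal carbon is lowered to the alcohol, and its C–O bond is traced back to the terminal alkene of 3. The forward steps must place oxygen on the terminal carbon only and stop the oxidation at the aldehyde.

3 to 1 and 2: the phenolic O–CH2Ph bond is cut, which leads to two bulk chemicals; the forward alkylation must not move the allyl double bond into conjugation.

## Other disconnections considered

Alternative 1: The cut is made at C2–C3 and C5–C6, which reduces the chain to propane-1,3-diol A1 as the C3–C4–C5 unit and two molecules of allyl acetate A2 as the source of C1–C2 and C6–C7. In the forward key step A1 would be allylated at both carbinol carbons by transfer hydrogenation with A2 under the cyclometallated iridium catalyst assembled from [Ir(cod)Cl]2, one enantiomer of Cl,MeO-BIPHEP, 4-chloro-3-nitrobenzoic acid and Cs2CO3. Each alcohol is dehydrogenated to the aldehyde at the metal and captured by the allyl complex formed from A2, to give (4S,6S)-nona-1,8-diene-4,6-diol A3 with no ring formed.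
- In its favour: both stereocentres would come from an achiral, trivial diol in one catalytic operation. The two-fold addition should raise the enantiomeric purity, because a mismatched first addition ends in a separable diastereomer and not in the enantiomer, and no material is discarded as an unwanted enantiomer. On absolute stereocontrol and on the number of steps up to the stereodefining event this alternative is the better of the two.
- Against it here: the allyl units do not map onto the ArCH2CH2 termini, because the terminal methylene carbons of A3 are surplus. After diol protection both alkenes would have to be cleaved oxidatively, an aryl nucleophile added to each β-alkoxy aldehyde (which is prone to elimination) and the two new benzylic hydroxyls removed again. That is some five or six operations before the monoacetylation and deprotection that both plans share.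
- Comparison: structurally, the chosen plan assembles the complete C1–C7 diaryl skeleton first and needs only three steps after its key step. Mechanistically, Alternative 1 relies on catalyst control at both centres, whereas the chosen plan relies on one reagent-controlled step plus an intramolecular hydride delivery. In overall step count the chosen plan should be shorter, at the price of the half of 10 that is not epoxidised.

Alternative 2: The cut is made at the two aryl–CH2 bonds (ring carbon to C1 and ring carbon to C7). This leads back to the trans-divinyl acetonide (4R,6R)-4,6-diethenyl-2,2-dimethyl-1,3-dioxane A4 as the C2-symmetric core and to two molecules of 1-(benzyloxy)-4-bromo-2-methoxybenzene A5 as the aryl partner. The descriptors of A4 are R,R although its spatial arrangement is that of the S,S product, because vinyl outranks the ring methylene whereas the saturated side chain does not. In the forward key step both vinyl groups of A4 would be hydroborated with 9-BBN and the two primary carbon–boron bonds so formed coupled with A5 under PdCl2(dppf) and aqueous base (B-alkyl Suzuki–Miyaura coupling). The product would be (4S,6S)-4,6-bis{2-[4-(benzyloxy)-3-methoxyphenyl]ethyl}-2,2-dimethyl-1,3-dioxane A6 and no ring is closed.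
- In its favour: the step is highly convergent, the C2 symmetry makes both ends equivalent so that one set of conditions serves twice, the diol arrives protected, the aryl partner could be varied late, and nothing is lost to a resolution. On convergence and material throughput it is the better plan.
- Against it: the key step creates no stereocentre. A4 would have to be secured enantiopure beforehand, for example by asymmetric hydrogenation of a 1,3-diketone and installation of the vinyl groups, in about four to five steps. A double coupling is also only as good as its weaker half, with protodeboronation and β-hydride elimination as the expected leaks.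
- Comparison: after acid hydrolysis of the acetonide of A6 this route would meet the chosen one at 12, so the endgame is identical and the total length about equal. Structurally both plans pass through the same C2-symmetric diol. Mechanistically the chosen plan generates the stereochemistry inside the sequence from a racemate by reagent control, while Alternative 2 imports it and spends its key step on skeletal bonds only.

Alternative 3: Three bonds are cut: the bond from the C5 oxygen to C1 (which makes that oxygen a ring oxygen), C1–C2 and C3–OAc. This leads back to the homoallylic alcohol (3S)-1-[4-(benzyloxy)-3-methoxyphenyl]hex-5-en-3-ol A7 as the chiral component and to 4-(benzyloxy)-3-methoxybenzaldehyde A8 as the second component; one enantioselective allylation of 6 would provide A7. In the forward key step A7 and A8 would condense under BF3·OEt2 and acetic acid to an oxocarbenium ion that cyclises through a chair with both substituents equatorial (Prins cyclisation, 6-endo closure of the tetrahydropyran). The C3 cation would be captured equatorially by acetate to give the all-cis pyran (2S,4R,6S)-2-[4-(benzyloxy)-3-methoxyphenyl]-6-{2-[4-(benzyloxy)-3-methoxyphenyl]ethyl}oxan-4-yl acetate A9 as the product of the key step. Hydrogenolysis of A9 would then cleave the benzylic ring C1–O bond together with the two benzyl ethers and lead directly to 15, since the all-cis ring corresponds to the anti C3/C5 pattern with the acetate already on C3 and the hydroxyl on C5.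
- In its favour: this is the shortest plan by a clear margin (about six steps against ten), it needs no separate monoacetylation, and the relative configuration comes from a well-ordered chair. On step economy it is the better plan.
- Against it here: the aldehyde A8 is an electron-rich 4-alkoxybenzaldehyde. The stabilised benzylic oxocarbenium ion is the case in which reversible 2-oxonia-Cope rearrangement and allyl transfer are most to be feared; these would erode the configurational purity at C5 and produce symmetric pyrans by side-chain exchange. Fluoride capture from BF3·OEt2 can compete with acetate, and the cyclic benzylic ether should be cleaved more slowly than the benzyl ethers, so forcing conditions may be needed.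
- Comparison: the final deprotection is the same operation in both plans and equal in risk apart from that ring C–O bond. The chosen plan is longer, but its two stereodefining steps do not depend on the electronic nature of the arene. The stereochemical integrity of Alternative 3 depends on suppressing a cationic pathway that this particular arene favours.

Key step: step 7

Step 1
Reactants: 1 eugenol (4-allyl-2-methoxyphenol); 2 benzyl bromide
Product: 3 4-allyl-1-(benzyloxy)-2-methoxybenzene
Conditions: K2CO3, acetone, reflux
Reagents that add atoms: none
Why: Williamson etherification of the phenoxide with a benzylic bromide (SN2); the weak carbonate base should not move the allyl double bond into conjugation, and the benzyl ether masks the phenol for all metal-mediated steps that follow.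

Step 2
Reactants: 3 4-allyl-1-(benzyloxy)-2-methoxybenzene
Product: 5 3-[4-(benzyloxy)-3-methoxyphenyl]propan-1-ol, via alkylborane 4 (not isolated)
Conditions: 9-BBN, THF, 0 °C to rt; then aq. NaOH, 30% H2O2, 0 °C to rt
Reagents that add atoms: 9-borabicyclo[3.3.1]nonane (9-BBN), B1C2CCCC1CCC2 (boron and bicycle of 4 only); hydrogen peroxide, OO (hydroxyl oxygen of 5)
Why: Hydroboration–oxidation: the bulky dialkylborane places boron on the terminal carbon of the monosubstituted alkene, and alkaline peroxide replaces the C–B bond by C–O; the aryl ethers are inert.

Step 3
Reactants: 5 3-[4-(benzyloxy)-3-methoxyphenyl]propan-1-ol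
Product: 6 3-[4-(benzyloxy)-3-methoxyphenyl]propanal
Conditions: 2,2,6,6-tetramethylpiperidin-1-oxyl (TEMPO, 10 mol %), PhI(OAc)2, CH2Cl2, rt
Reagents that add atoms: none
Why: Oxoammonium-mediated oxidation of a primary alcohol, which under non-aqueous conditions should stop at the aldehyde; the arene carries only ether oxygens and no free phenol, so the oxidant has no other point of attack.

Step 4
Reactants: 6 3-[4-(benzyloxy)-3-methoxyphenyl]propanal; 7 vinylmagnesium bromide
Product: 8 rac-5-[4-(benzyloxy)-3-methoxyphenyl]pent-1-en-3-ol
Conditions: THF, −78 to 0 °C; then sat. aq. NH4Cl
Reagents that add atoms: none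
Why: Grignard 1,2-addition to an unhindered aliphatic aldehyde; the new carbinol (C5) is formed as the racemate on purpose, because step 7 selects the S enantiomer.

Step 5
Reactants: 6 3-[4-(benzyloxy)-3-methoxyphenyl]propanal
Product: 9 1-(benzyloxy)-4-(but-3-en-1-yl)-2-methoxybenzene
Conditions: Ph3PCH3Br, KOtBu, THF, 0 °C to rt
Reagents that add atoms: methyltriphenylphosphonium bromide, C[P+](c1ccccc1)(c1ccccc1)c1ccccc1.[Br-]
Why: Wittig methylenation with the non-stabilised ylide turns the aldehyde carbon into C3 of a terminal alkene; no stereochemical issue arises.

Step 6
Reactants: 8 rac-5-[4-(benzyloxy)-3-methoxyphenyl]pent-1-en-3-ol; 9 1-(benzyloxy)-4-(but-3-en-1-yl)-2-methoxybenzene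
Product: 10 rac-(4E)-1,7-bis[4-(benzyloxy)-3-methoxyphenyl]hept-4-en-3-ol
Conditions: second-generation Grubbs catalyst RuCl2(=CHPh)(H2IMes)(PCy3) (5 mol %), 9 (2.5 equiv), CH2Cl2, 40 °C
Reagents that add atoms: none
Why: Olefin cross-metathesis between a secondary allylic alcohol, which homodimerises slowly, and an unhindered terminal alkene, whose homodimer stays metathesis-active, is the pairing that favours the cross product; secondary metathesis should enrich the thermodynamically preferred E isomer while ethene escapes. Any Z isomer is a poor substrate in step 7 and should stay behind with the unreacted alcohol.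

Step 7
Reactants: 10 rac-(4E)-1,7-bis[4-(benzyloxy)-3-methoxyphenyl]hept-4-en-3-ol
Product: 11 (1S)-3-[4-(benzyloxy)-3-methoxyphenyl]-1-[(2S,3S)-3-{2-[4-(benzyloxy)-3-methoxyphenyl]ethyl}oxiran-2-yl]propan-1-ol
Conditions: Ti(OiPr)4 (10 mol %), L-(+)-diisopropyl tartrate (15 mol %), t-BuOOH (0.5 equiv, anhydrous in decane), 4 Å molecular sieves, CH2Cl2, −20 °C
Reagents that add atoms: tert-butyl hydroperoxide, CC(C)(C)OO
Why: Ligand exchange on the dimeric complex formed from Ti(OiPr)4 and the tartrate puts the C5 alkoxide of 10 and the η2-bound tert-butyl peroxide on the same titanium centre, and the distal peroxide oxygen is transferred to the C3=C4 π bond within this complex. The closest known reaction type is the Sharpless kinetic resolution of secondary (E)-allylic alcohols that carry unbranched alkyl groups. The oxirane is closed by a concerted, suprafacial oxygen-atom transfer in which C3–O and C4–O form on one face in a single event, so the E geometry is carried over as the trans ring. The configurations of C3 and C4 (both S) are set by the L-(+)-tartrate ligand, which fixes the alkene face presented to the peroxide. C5 is not created but selected, because in the S enantiomer the C6 chain points into open space and only the C5–H bond faces the tartrate ester groups, so this enantiomer should react much faster and give the erythro product, while the R enantiomer is left and is removed by chromatography. The step needs a large rate ratio between the enantiomers and high erythro selectivity, and the substrate secures both by having an (E)-1,2-disubstituted alkene with no substituent cis to the carbinol and only unbranched methylene groups at C2 and C6, the class for which this resolution is most dependable. The benzyl ethers keep the phenol oxygens off titanium, there is no second alkene to compete, and limiting the peroxide to half an equivalent stops the reaction before the slow enantiomer is drawn in.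

Step 8
Reactants: 11 (1S)-3-[4-(benzyloxy)-3-methoxyphenyl]-1-[(2S,3S)-3-{2-[4-(benzyloxy)-3-methoxyphenyl]ethyl}oxiran-2-yl]propan-1-ol
Product: 12 (3S,5S)-1,7-bis[4-(benzyloxy)-3-methoxyphenyl]heptane-3,5-diol
Conditions: NaAlH2(OCH2CH2OCH3)2 (toluene solution), THF, 0 °C to rt; then aq. potassium sodium tartrate
Reagents that add atoms: none
Why: The C5 hydroxyl becomes an alkoxyaluminate whose remaining Al–H is delivered intramolecularly to the nearer oxirane carbon C4 (SN2 opening, the established 1,3-diol-selective reduction of 2,3-epoxy alcohols with this reagent). C4 becomes a methylene and the C3–O and C5–O bonds are untouched, so the erythro/trans arrangement should emerge as the anti (3S,5S) diol.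

Step 9
Reactants: 12 (3S,5S)-1,7-bis[4-(benzyloxy)-3-methoxyphenyl]heptane-3,5-diol
Product: 14 (3S,5S)-1,7-bis[4-(benzyloxy)-3-methoxyphenyl]-5-hydroxyheptan-3-yl acetate, via cyclic orthoacetate 13 (not isolated)
Conditions: MeC(OMe)3, pyridinium p-toluenesulfonate (5 mol %), CH2Cl2, rt; then AcOH–H2O (4:1), rt
Reagents that add atoms: trimethyl orthoacetate, COC(C)(OC)OC; water, O
Why: Acid-catalysed orthoester exchange ties both hydroxyls to one acetyl-level carbon as a 2-methoxy-2-methyl-1,3-dioxane; mild aqueous acid ionises it to the dioxacarbenium ion, water adds at that carbon and the hemi-orthoester collapses to the hydroxy acetate, so exactly one acetyl group is delivered. The two ring oxygens are homotopic in the C2-symmetric diol, so either mode of opening gives the same compound, and neither carbinol C–O bond is broken.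

Step 10
Reactants: 14 (3S,5S)-1,7-bis[4-(benzyloxy)-3-methoxyphenyl]-5-hydroxyheptan-3-yl acetate
Product: 15 (3S,5S)-5-hydroxy-1,7-bis(4-hydroxy-3-methoxyphenyl)heptan-3-yl acetate
Conditions: H2 (1 atm), 10% Pd/C, EtOAc–EtOH, rt
Reagents that add atoms: none
Why: Hydrogenolysis of the two aryl benzyl ethers over Pd/C under neutral conditions; the acetate, the free secondary hydroxyl and the non-oxygenated benzylic C1 and C7 positions should not be affected, and a 1,3-acetyl shift would be degenerate.

Compound list

1 | eugenol (4-allyl-2-methoxyphenol) | COc1cc(CC=C)ccc1O | starting material
2 | benzyl bromide | BrCc1ccccc1 | starting material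
3 | 4-allyl-1-(benzyloxy)-2-methoxybenzene | COc1cc(CC=C)ccc1OCc1ccccc1 | intermediate
4 | 9-{3-[4-(benzyloxy)-3-methoxyphenyl]propyl}-9-borabicyclo[3.3.1]nonane | COc1cc(CCCB2C3CCCC2CCC3)ccc1OCc1ccccc1 | intermediate
5 | 3-[4-(benzyloxy)-3-methoxyphenyl]propan-1-ol | COc1cc(CCCO)ccc1OCc1ccccc1 | intermediate
6 | 3-[4-(benzyloxy)-3-methoxyphenyl]propanal | COc1cc(CCC=O)ccc1OCc1ccccc1 | intermediate
7 | vinylmagnesium bromide | C=C[Mg]Br | starting material
8 | rac-5-[4-(benzyloxy)-3-methoxyphenyl]pent-1-en-3-ol | COc1cc(CCC(O)C=C)ccc1OCc1ccccc1 | intermediate
9 | 1-(benzyloxy)-4-(but-3-en-1-yl)-2-methoxybenzene | COc1cc(CCC=C)ccc1OCc1ccccc1 | intermediate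
10 | rac-(4E)-1,7-bis[4-(benzyloxy)-3-methoxyphenyl]hept-4-en-3-ol | COc1cc(CCC(O)/C=C/CCc2ccc(OCc3ccccc3)c(OC)c2)ccc1OCc1ccccc1 | intermediate
11 | (1S)-3-[4-(benzyloxy)-3-methoxyphenyl]-1-[(2S,3S)-3-{2-[4-(benzyloxy)-3-methoxyphenyl]ethyl}oxiran-2-yl]propan-1-ol | COc1cc(CC[C@H](O)[C@@H]2O[C@H]2CCc3ccc(OCc4ccccc4)c(OC)c3)ccc1OCc1ccccc1 | intermediate
12 | (3S,5S)-1,7-bis[4-(benzyloxy)-3-methoxyphenyl]heptane-3,5-diol | COc1cc(CC[C@H](O)C[C@@H](O)CCc2ccc(OCc3ccccc3)c(OC)c2)ccc1OCc1ccccc1 | intermediate
13 | (4S,6S)-4,6-bis{2-[4-(benzyloxy)-3-methoxyphenyl]ethyl}-2-methoxy-2-methyl-1,3-dioxane | COc1cc(CC[C@H]2C[C@H](CCc3ccc(OCc4ccccc4)c(OC)c3)OC(C)(OC)O2)ccc1OCc1ccccc1 | intermediate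
14 | (3S,5S)-1,7-bis[4-(benzyloxy)-3-methoxyphenyl]-5-hydroxyheptan-3-yl acetate | COc1cc(CC[C@H](O)C[C@H](CCc2ccc(OCc3ccccc3)c(OC)c2)OC(C)=O)ccc1OCc1ccccc1 | intermediate
15 | (3S,5S)-5-hydroxy-1,7-bis(4-hydroxy-3-methoxyphenyl)heptan-3-yl acetate | COc1cc(CC[C@H](O)C[C@H](CCc2ccc(O)c(OC)c2)OC(C)=O)ccc1O | target

Total step count: 10.
Longest linear sequence: 9 steps from 1 (steps 1, 2, 3, 4, 6, 7, 8, 9, 10; the branch through step 5 is equally long).

Steps least certain to work

Step 7 (key step). The discrimination between the two enantiomers may be insufficient at the conversion needed, so that epoxidation of the slow enantiomer lowers the configurational purity; adventitious water may deactivate the catalyst, and prolonged contact with the Lewis-acidic Ti(OiPr)4–tartrate complex may open the epoxide. Part of any leak corrects itself: the threo epoxide from the slow enantiomer would become the meso diol in step 8, a diastereomer of 12 that can be separated, and only erythro product from the slow enantiomer would lower the enantiomeric purity. The fallback sets the C5 configuration first and then epoxidises without resolution. It sets out from 10 (the unreacted R enantiomer from step 7 can be fed in at the same point). Oxidation with MnO2 in CH2Cl2 would give (4E)-1,7-bis[4-(benzyloxy)-3-methoxyphenyl]hept-4-en-3-one F1 as a conjugated enone. Enantioselective 1,2-reduction of F1 with catecholborane and the (R)-B-methyl oxazaborolidine derived from diphenylprolinol (CBS reduction) in toluene at −78 °C should give, by the usual model, (3S,4E)-1,7-bis[4-(benzyloxy)-3-methoxyphenyl]hept-4-en-3-ol F2 as a single enantiomer. F2 would then be epoxidised with a full equivalent of t-BuOOH under the Ti(OiPr)4/L-(+)-diisopropyl tartrate conditions of step 7, now as a matched reaction, and the route is rejoined at 11.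

Step 6. Homo-coupling of either partner may outrun the cross-coupling, E selectivity may be incomplete, and Ru–H species formed by decomposition of RuCl2(=CHPh)(H2IMes)(PCy3) may shift the double bond or isomerise the allylic alcohol to a ketone. The fallback builds the alkene from an alkyne and sets out from 6. Homologation with dimethyl (1-diazo-2-oxopropyl)phosphonate and K2CO3 in MeOH would give 1-(benzyloxy)-4-(but-3-yn-1-yl)-2-methoxybenzene F3 as the terminal alkyne. Deprotonation of F3 with n-BuLi in THF at −78 °C and addition to a second portion of 6 would give rac-1,7-bis[4-(benzyloxy)-3-methoxyphenyl]hept-4-yn-3-ol F4 as the propargylic alcohol. Hydroxyl-directed trans-hydroalumination of F4 with NaAlH2(OCH2CH2OCH3)2 in THF and protonolysis should give only the E allylic alcohol, and the route is rejoined at 10; compounds 8 and 9 are then not needed.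

Step 8. Regiocontrol may be lost through intermolecular hydride attack at C3, or the epoxide may migrate under the basic conditions before it is reduced. The fallback breaks the C4–O bond by electron transfer and sets out from 11. Dess–Martin oxidation of the C5 carbinol (NaHCO3, CH2Cl2) would give 3-[4-(benzyloxy)-3-methoxyphenyl]-1-[(2R,3S)-3-{2-[4-(benzyloxy)-3-methoxyphenyl]ethyl}oxiran-2-yl]propan-1-one F5 as the epoxy ketone, and the descriptor change at the oxirane carbon is only a change of priorities. SmI2 in THF–MeOH at −78 °C should cleave the C4–O bond of F5 next to the ketyl and give (5S)-1,7-bis[4-(benzyloxy)-3-methoxyphenyl]-5-hydroxyheptan-3-one F6 with the oxygen-bearing stereocentre from the epoxidation intact. Hydroxyl-directed anti reduction of F6 with Me4NBH(OAc)3 in MeCN–AcOH at −20 °C would re-create the second carbinol, and the route is rejoined at 12.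

Step 9. Hydrolysis may run on to the diol, or the orthoester exchange may stay incomplete, so that diol and monoacetate are obtained together. The fallback activates one oxygen through a dibutylstannylene acetal and sets out from 12. Heating with Bu2SnO in toluene with removal of water would give (4S,6S)-4,6-bis{2-[4-(benzyloxy)-3-methoxyphenyl]ethyl}-2,2-dibutyl-1,3,2-dioxastanninane F7 as the stannylene acetal. Acetyl chloride at 0 °C should acylate one tin-bound oxygen of F7 only, and aqueous work-up rejoins the route at 14.

## Further compounds

F1 | step 7 | (4E)-1,7-bis[4-(benzyloxy)-3-methoxyphenyl]hept-4-en-3-one | COc1cc(CCC(=O)/C=C/CCc2ccc(OCc3ccccc3)c(OC)c2)ccc1OCc1ccccc1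
F2 | step 7 | (3S,4E)-1,7-bis[4-(benzyloxy)-3-methoxyphenyl]hept-4-en-3-ol | COc1cc(CC[C@H](O)/C=C/CCc2ccc(OCc3ccccc3)c(OC)c2)ccc1OCc1ccccc1
F3 | step 6 | 1-(benzyloxy)-4-(but-3-yn-1-yl)-2-methoxybenzene | COc1cc(CCC#C)ccc1OCc1ccccc1
F4 | step 6 | rac-1,7-bis[4-(benzyloxy)-3-methoxyphenyl]hept-4-yn-3-ol | COc1cc(CCC(O)C#CCCc2ccc(OCc3ccccc3)c(OC)c2)ccc1OCc1ccccc1
F5 | step 8 | 3-[4-(benzyloxy)-3-methoxyphenyl]-1-[(2R,3S)-3-{2-[4-(benzyloxy)-3-methoxyphenyl]ethyl}oxiran-2-yl]propan-1-one | COc1cc(CCC(=O)[C@@H]2O[C@H]2CCc3ccc(OCc4ccccc4)c(OC)c3)ccc1OCc1ccccc1
F6 | step 8 | (5S)-1,7-bis[4-(benzyloxy)-3-methoxyphenyl]-5-hydroxyheptan-3-one | COc1cc(CCC(=O)C[C@@H](O)CCc2ccc(OCc3ccccc3)c(OC)c2)ccc1OCc1ccccc1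
F7 | step 9 | (4S,6S)-4,6-bis{2-[4-(benzyloxy)-3-methoxyphenyl]ethyl}-2,2-dibutyl-1,3,2-dioxastanninane | COc1cc(CC[C@H]2C[C@H](CCc3ccc(OCc4ccccc4)c(OC)c3)O[Sn](CCCC)(CCCC)O2)ccc1OCc1ccccc1
A1 | alternative 1 | propane-1,3-diol | OCCCO
A2 | alternative 1 | allyl acetate | C=CCOC(C)=O
A3 | alternative 1 | (4S,6S)-nona-1,8-diene-4,6-diol | C=CC[C@H](O)C[C@H](CC=C)O
A4 | alternative 2 | (4R,6R)-4,6-diethenyl-2,2-dimethyl-1,3-dioxane | C=C[C@H]1C[C@H](C=C)OC(C)(C)O1
A5 | alternative 2 | 1-(benzyloxy)-4-bromo-2-methoxybenzene | COc1cc(Br)ccc1OCc1ccccc1
A6 | alternative 2 | (4S,6S)-4,6-bis{2-[4-(benzyloxy)-3-methoxyphenyl]ethyl}-2,2-dimethyl-1,3-dioxane | COc1cc(CC[C@H]2C[C@H](CCc3ccc(OCc4ccccc4)c(OC)c3)OC(C)(C)O2)ccc1OCc1ccccc1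
A7 | alternative 3 | (3S)-1-[4-(benzyloxy)-3-methoxyphenyl]hex-5-en-3-ol | COc1cc(CC[C@H](O)CC=C)ccc1OCc1ccccc1
A8 | alternative 3 | 4-(benzyloxy)-3-methoxybenzaldehyde | COc1cc(C=O)ccc1OCc1ccccc1
A9 | alternative 3 | (2S,4R,6S)-2-[4-(benzyloxy)-3-methoxyphenyl]-6-{2-[4-(benzyloxy)-3-methoxyphenyl]ethyl}oxan-4-yl acetate | COc1cc(CC[C@H]2C[C@@H](OC(C)=O)C[C@@H](c3ccc(OCc4ccccc4)c(OC)c3)O2)ccc1OCc1ccccc1
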